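The cyclohexane is the only ring; its atoms are numbered C1 (CH bearing the chain), C2 (CMe2), C3 (CHMe), C4, C5, C6 (C=CH2), and everything rests on closing it at C1–C6. The exocyclic methylene on C6 next to C1–H, with the arm on C1 read as a former vinyl group, is an Alder-ene retron. Palladium-hydride cycloisomerisation of the acyclic 1,7-enyne 10 (terminal alkyne, E-propenyl on the CMe2 carbon) should form the ring, the methylene, the C1 stereocentre (trans to the C3 methyl) and a vinyl handle in one step. Enyne 10 comes from an Ireland–Claisen rearrangement. The vinyl group is grown into a geranyl-type phosphate, which a citronellal-derived alkenylalane attacks SN2′ under chiral copper catalysis.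

Key step: step 7

Assumption: in step 22 the antipode of the chiral imidazolinium ligand is taken that directs the alkenyl group to the Si face of C3 of phosphate 17; both antipodes are accessible from the two enantiomers of 1,2-diphenylethylenediamine.

Step 1
Reactants: 1 4-methylpent-3-en-2-one (mesityl oxide)
Product: 2 (2S)-4-methylpent-3-en-2-ol
Conditions: (R)-2-methyl-CBS-oxazaborolidine (10 mol %), catecholborane, toluene, −78 °C
Reagents that add atoms: none
Why: Corey–Bakshi–Shibata reduction; the oxazaborolidine–borane complex binds the carbonyl anti to the larger alkenyl group and delivers hydride 1,2 to one face, which should give the (S)-allylic alcohol.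

Step 2
Reactants: 2 (2S)-4-methylpent-3-en-2-ol
Product: 3 (2S)-4-methylpent-3-en-2-yl propanoate
Conditions: EtCOCl, pyridine, DMAP (cat.), CH2Cl2, 0 °C
Reagents that add atoms: propanoyl chloride, CCC(=O)Cl
Why: O-acylation of a secondary allylic alcohol under basic conditions that do not ionise the allylic C–O bond.

Step 3
Reactants: 3 (2S)-4-methylpent-3-en-2-yl propanoate
Product: 6 (2R,4E)-2,3,3-trimethylhex-4-enoic acid, via silyl ketene acetal 4 (not isolated), via trimethylsilyl ester 5 (not isolated)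
Conditions: LDA, THF, −78 °C; TMSCl/Et3N; −78 → 55 °C; 1 M HCl
Reagents that add atoms: none
Why: Ireland–Claisen rearrangement; kinetic enolisation in THF gives the E(O)-enolate, trapped as the (E)-silyl ketene acetal, and its chair [3,3] shift with the carbinol methyl equatorial should transfer the (S) carbinol chirality to C2 (R) while forming the gem-dimethyl quaternary carbon and the E-propenyl group (enolate geometry is the element that has to be controlled).

Step 4
Reactants: 6 (2R,4E)-2,3,3-trimethylhex-4-enoic acid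
Product: 7 (2R,4E)-2,3,3-trimethylhex-4-en-1-ol
Conditions: LiAlH4, THF, 0 °C → reflux
Reagents that add atoms: none
Why: LiAlH4 reduces the hindered carboxylic acid to the primary alcohol without touching the isolated alkene or the stereocentre.

Step 5
Reactants: 7 (2R,4E)-2,3,3-trimethylhex-4-en-1-ol
Product: 9 trimethyl[(5S,7E)-5,6,6-trimethylnon-7-en-1-yn-1-yl]silane, via triflate 8 (not isolated)
Conditions: Tf2O, pyridine, CH2Cl2, −78 °C; then LiCH2C≡CSiMe3 (from 1-(trimethylsilyl)prop-1-yne, n-BuLi), THF/DMPU, −78 → −20 °C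
Reagents that add atoms: 1-(trimethylsilyl)prop-1-yne, CC#C[Si](C)(C)C
Why: SN2 displacement of a primary triflate (chosen because the CH2 is β-branched) by the propargylic lithium reagent, which reacts at its CH2 terminus; the stereocentre is not involved.

Step 6
Reactants: 9 trimethyl[(5S,7E)-5,6,6-trimethylnon-7-en-1-yn-1-yl]silane
Product: 10 (5S,7E)-5,6,6-trimethylnon-7-en-1-yne
Conditions: K2CO3, MeOH, 23 °C
Reagents that add atoms: none
Why: Base-mediated protodesilylation of the alkynylsilane.

Step 7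
Reactants: 10 (5S,7E)-5,6,6-trimethylnon-7-en-1-yne
Product: 11 (1S,3S)-1-ethenyl-2,2,3-trimethyl-6-methylidenecyclohexane
Conditions: Pd2(dba)3·CHCl3 (2.5 mol %), P(o-tol)3 (10 mol %), AcOH (20 mol %), benzene, 60 °C
Reagents that add atoms: none
Why: Pd(0) and AcOH generate H–Pd–OAc, which adds across the terminal alkyne with Pd on the internal carbon (C6); the alkenyl–Pd then inserts the tethered E-propenyl C=C syn, and β-hydride elimination from the terminal methyl releases the 1,4-diene and returns the hydride. The closest known reaction type is the Pd-catalysed Alder-ene cycloisomerisation of 1,6- and 1,7-enynes, here assisted by the gem-dimethyl group in the tether. The ring closes by a 6-exo-trig carbopalladation that forms C6–C1. The new C1 stereocentre is controlled by the existing C3 centre: insertion needs the Pd–C6 bond and the C1=C bond coplanar, which holds the CH(Pd)CH3 carbon perpendicular to the forming exocyclic alkene, i.e. axial on C1 and free of A(1,3) strain, and a chair with the C3 methyl equatorial avoids a 1,3-diaxial clash with that carbon, so C1 should come out trans to the C3 methyl (1S,3S). The step needs Markovnikov hydropalladation (favoured by chelation of the alkene) and β-hydride loss from CH3 instead of from C1–H (three accessible primary hydrogens against one hindered methine), which together place the methylene on C6 and the vinyl group on C1; the C3 centre is not touched.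

Step 8
Reactants: 12 ethyl 3-oxobutanoate (ethyl acetoacetate)
Product: 13 ethyl (2E)-3-(trifluoromethanesulfonyloxy)but-2-enoate
Conditions: Tf2O, aq. Me4NOH, hexanes, 5 °C
Reagents that add atoms: trifluoromethanesulfonic anhydride, O=S(=O)(OS(=O)(=O)C(F)(F)F)C(F)(F)F
Why: O-triflation of the non-chelated tetraalkylammonium enolate of the β-keto ester, which should give the E enol triflate (triflate trans to the ester).

Step 9
Reactants: 11 (1S,3S)-1-ethenyl-2,2,3-trimethyl-6-methylidenecyclohexane, 13 ethyl (2E)-3-(trifluoromethanesulfonyloxy)but-2-enoate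
Product: 15 ethyl (2E)-3-methyl-5-[(1S,3S)-2,2,3-trimethyl-6-methylidenecyclohexyl]pent-2-enoate, via alkyldisiamylborane 14 (not isolated)
Conditions: Sia2BH (from BH3·SMe2 and 2-methylbut-2-ene), THF, 0 °C; then 13, PdCl2(dppf) (5 mol %), K3PO4, H2O, THF/DMF, 50 °C
Reagents that add atoms: none
Why: Disiamylborane should add anti-Markovnikov to the monosubstituted vinyl group in preference to the 1,1-disubstituted exocyclic alkene, and the primary alkylborane then undergoes B-alkyl Suzuki–Miyaura coupling with the enol triflate with retention of the E geometry.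

Step 10
Reactants: 15 ethyl (2E)-3-methyl-5-[(1S,3S)-2,2,3-trimethyl-6-methylidenecyclohexyl]pent-2-enoate
Product: 16 (2E)-3-methyl-5-[(1S,3S)-2,2,3-trimethyl-6-methylidenecyclohexyl]pent-2-en-1-ol
Conditions: DIBAL-H, CH2Cl2, −78 °C; Rochelle salt
Reagents that add atoms: none
Why: 1,2-Reduction of the conjugated ester to the allylic alcohol; the isolated alkenes are inert to DIBAL-H at low temperature.

Step 11
Reactants: 16 (2E)-3-methyl-5-[(1S,3S)-2,2,3-trimethyl-6-methylidenecyclohexyl]pent-2-en-1-ol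
Product: 17 diethyl (2E)-3-methyl-5-[(1S,3S)-2,2,3-trimethyl-6-methylidenecyclohexyl]pent-2-en-1-yl phosphate
Conditions: (EtO)2P(O)Cl, Et3N, DMAP (cat.), CH2Cl2, 0 °C
Reagents that add atoms: diethyl chlorophosphate, CCOP(Cl)(=O)OCC
Why: O-phosphorylation of the primary allylic alcohol installs the leaving group for allylic substitution.

Step 12
Reactants: 18 (3S)-3,7-dimethyloct-6-enal ((S)-citronellal)
Product: 20 (3S)-3,7-dimethyloct-6-en-1-yne, via alkenyl nonaflate 19 (not isolated)
Conditions: C4F9SO2F, phosphazene base P2-Et, DMF, −30 → 23 °C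
Reagents that add atoms: none
Why: One-pot enol nonaflate formation and base-induced E2 elimination turns the CH2–CHO unit into a terminal alkyne without change in carbon count; the stereocentre is β to the carbonyl and cannot enolise.

Step 13
Reactants: 20 (3S)-3,7-dimethyloct-6-en-1-yne
Product: 22 trimethyl[(3S)-3,7-dimethyloct-6-en-1-yn-1-yl]silane, via lithium acetylide 21 (not isolated)
Conditions: n-BuLi, THF, −78 °C; TMSCl, −78 → 0 °C
Reagents that add atoms: chlorotrimethylsilane, C[Si](C)(C)Cl
Why: Deprotonation and C-silylation mask the acidic alkyne C–H for the later Grignard step.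

Step 14
Reactants: 22 trimethyl[(3S)-3,7-dimethyloct-6-en-1-yn-1-yl]silane
Product: 23 (2E,6S)-2,6-dimethyl-8-(trimethylsilyl)oct-2-en-7-yn-1-ol
Conditions: SeO2 (cat.), t-BuOOH, salicylic acid (cat.), CH2Cl2, 23 °C
Reagents that add atoms: tert-butyl hydroperoxide, CC(C)(C)OO
Why: Selenium dioxide allylic oxidation (ene reaction, then [2,3]-sigmatropic shift) should attack the E-methyl group of the trisubstituted alkene and give the E-allylic alcohol.

Step 15
Reactants: 23 (2E,6S)-2,6-dimethyl-8-(trimethylsilyl)oct-2-en-7-yn-1-ol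
Product: 24 [(3S,6E)-8-bromo-3,7-dimethyloct-6-en-1-yn-1-yl]trimethylsilane
Conditions: CBr4, PPh3, CH2Cl2, −20 → 0 °C
Reagents that add atoms: carbon tetrabromide, BrC(Br)(Br)Br
Why: Appel bromination of the primary allylic alcohol under neutral conditions, without allylic transposition at low temperature.

Step 16
Reactants: 25 (4S)-4-benzyl-1,3-oxazolidin-2-one
Product: 26 (4S)-4-benzyl-3-(3-methylbut-2-enoyl)-1,3-oxazolidin-2-one
Conditions: 3-methylbut-2-enoyl chloride, Et3N, LiCl, THF, 0 → 23 °C
Reagents that add atoms: 3-methylbut-2-enoyl chloride, CC(C)=CC(=O)Cl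
Why: N-acylation of the oxazolidinone under mild LiCl/Et3N activation.

Step 17
Reactants: 26 (4S)-4-benzyl-3-(3-methylbut-2-enoyl)-1,3-oxazolidin-2-one
Product: 28 (4S)-4-benzyl-3-[(2S)-2,3-dimethylbut-3-enoyl]-1,3-oxazolidin-2-one, via sodium dienolate 27 (not isolated)
Conditions: NaHMDS, THF, −78 °C; MeI, −78 °C
Reagents that add atoms: iodomethane, CI
Why: Evans alkylation in its deconjugative form; γ-deprotonation gives the chelated Z-dienolate, which should be methylated at the α-carbon anti to the benzyl group, setting the (S) centre that carries the isopropenyl group.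

Step 18
Reactants: 28 (4S)-4-benzyl-3-[(2S)-2,3-dimethylbut-3-enoyl]-1,3-oxazolidin-2-one
Product: 29 (2S)-2,3-dimethylbut-3-en-1-ol
Conditions: LiBH4, H2O (1 equiv), Et2O, 0 °C
Reagents that add atoms: none
Why: Reductive removal of the auxiliary gives the primary alcohol without epimerisation of the α-centre.

Step 19
Reactants: 29 (2S)-2,3-dimethylbut-3-en-1-ol
Product: 30 (3S)-4-bromo-2,3-dimethylbut-1-ene
Conditions: Ph3PBr2, imidazole, CH2Cl2, 0 °C
Reagents that add atoms: dibromotriphenylphosphorane, BrP(Br)(c1ccccc1)(c1ccccc1)c1ccccc1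
Why: Appel-type conversion of the primary alcohol into the bromide through the alkoxyphosphonium salt, with no free bromine to attack the alkene.

Step 20
Reactants: 30 (3S)-4-bromo-2,3-dimethylbut-1-ene, 24 [(3S,6E)-8-bromo-3,7-dimethyloct-6-en-1-yn-1-yl]trimethylsilane
Product: 32 trimethyl[(3S,6E,10R)-3,7,10,11-tetramethyldodeca-6,11-dien-1-yn-1-yl]silane, via Grignard reagent 31 (not isolated)
Conditions: 30, Mg, THF; then 24, Li2CuCl4 (3 mol %), THF, −78 → 0 °C
Reagents that add atoms: none
Why: Copper-catalysed coupling of the primary homoallylic Grignard reagent with the primary allylic bromide should occur at the α-carbon (SN2) with retention of the E-alkene; the β-stereocentre of the Grignard reagent is not affected.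

Step 21
Reactants: 32 trimethyl[(3S,6E,10R)-3,7,10,11-tetramethyldodeca-6,11-dien-1-yn-1-yl]silane
Product: 33 (3S,6E,10R)-3,7,10,11-tetramethyldodeca-6,11-dien-1-yne
Conditions: K2CO3, MeOH, 23 °C
Reagents that add atoms: none
Why: Protodesilylation frees the terminal alkyne.

Step 22
Reactants: 33 (3S,6E,10R)-3,7,10,11-tetramethyldodeca-6,11-dien-1-yne, 17 diethyl (2E)-3-methyl-5-[(1S,3S)-2,2,3-trimethyl-6-methylidenecyclohexyl]pent-2-en-1-yl phosphate
Product: 35 (1S,3S)-1-[(3S,4E,6S,9E,13R)-3-ethenyl-3,6,10,13,14-pentamethylpentadeca-4,9,14-trien-1-yl]-2,2,3-trimethyl-6-methylidenecyclohexane, via alkenylalane 34 (not isolated)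
Conditions: 33, DIBAL-H, hexanes, 55 °C; then 17, chiral sulfonate-bearing imidazolinium salt (2.5 mol %), CuCl2·2H2O (5 mol %), THF, −15 °C
Reagents that add atoms: none
Why: syn-Hydroalumination of the terminal alkyne gives the E-alkenylalane, which undergoes NHC–copper-catalysed enantioselective allylic substitution (SN2′) at C3 of the E-allylic phosphate; the catalyst selects the Si face of C3 and so should set the (S) quaternary centre while forming the vinyl group and keeping the E-alkenyl geometry.

Compound list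
1 | 4-methylpent-3-en-2-one (mesityl oxide) | CC(=O)C=C(C)C | starting material
2 | (2S)-4-methylpent-3-en-2-ol | C[C@H](O)C=C(C)C | intermediate
3 | (2S)-4-methylpent-3-en-2-yl propanoate | CCC(=O)O[C@@H](C)C=C(C)C | intermediate
4 | trimethyl{[(1E)-1-{[(2S)-4-methylpent-3-en-2-yl]oxy}prop-1-en-1-yl]oxy}silane | C/C=C(/O[Si](C)(C)C)O[C@@H](C)C=C(C)C | intermediate
5 | trimethylsilyl (2R,4E)-2,3,3-trimethylhex-4-enoate | C/C=C/C(C)(C)[C@@H](C)C(=O)O[Si](C)(C)C | intermediate
6 | (2R,4E)-2,3,3-trimethylhex-4-enoic acid | C/C=C/C(C)(C)[C@@H](C)C(=O)O | intermediate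
7 | (2R,4E)-2,3,3-trimethylhex-4-en-1-ol | C/C=C/C(C)(C)[C@@H](C)CO | intermediate
8 | (2R,4E)-2,3,3-trimethylhex-4-en-1-yl trifluoromethanesulfonate | C/C=C/C(C)(C)[C@@H](C)COS(=O)(=O)C(F)(F)F | intermediate
9 | trimethyl[(5S,7E)-5,6,6-trimethylnon-7-en-1-yn-1-yl]silane | C/C=C/C(C)(C)[C@@H](C)CCC#C[Si](C)(C)C | intermediate
10 | (5S,7E)-5,6,6-trimethylnon-7-en-1-yne | C/C=C/C(C)(C)[C@@H](C)CCC#C | intermediate
11 | (1S,3S)-1-ethenyl-2,2,3-trimethyl-6-methylidenecyclohexane | C=C[C@H]1C(=C)CC[C@H](C)C1(C)C | intermediate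
12 | ethyl 3-oxobutanoate (ethyl acetoacetate) | CCOC(=O)CC(C)=O | starting material
13 | ethyl (2E)-3-(trifluoromethanesulfonyloxy)but-2-enoate | CCOC(=O)/C=C(\C)OS(=O)(=O)C(F)(F)F | intermediate
14 | bis(3-methylbutan-2-yl){2-[(1S,3S)-2,2,3-trimethyl-6-methylidenecyclohexyl]ethyl}borane (siamyl centres unspecified) | CC(C)C(C)B(CC[C@H]1C(=C)CC[C@H](C)C1(C)C)C(C)C(C)C | intermediate
15 | ethyl (2E)-3-methyl-5-[(1S,3S)-2,2,3-trimethyl-6-methylidenecyclohexyl]pent-2-enoate | CCOC(=O)/C=C(\C)CC[C@H]1C(=C)CC[C@H](C)C1(C)C | intermediate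
16 | (2E)-3-methyl-5-[(1S,3S)-2,2,3-trimethyl-6-methylidenecyclohexyl]pent-2-en-1-ol | OC/C=C(\C)CC[C@H]1C(=C)CC[C@H](C)C1(C)C | intermediate
17 | diethyl (2E)-3-methyl-5-[(1S,3S)-2,2,3-trimethyl-6-methylidenecyclohexyl]pent-2-en-1-yl phosphate | CCOP(=O)(OCC)OC/C=C(\C)CC[C@H]1C(=C)CC[C@H](C)C1(C)C | intermediate
18 | (3S)-3,7-dimethyloct-6-enal ((S)-citronellal) | C[C@H](CC=O)CCC=C(C)C | starting material
19 | (3S)-3,7-dimethylocta-1,6-dien-1-yl nonafluorobutane-1-sulfonate (E/Z mixture at C1=C2) | C[C@H](C=COS(=O)(=O)C(F)(F)C(F)(F)C(F)(F)C(F)(F)F)CCC=C(C)C | intermediate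
20 | (3S)-3,7-dimethyloct-6-en-1-yne | C[C@H](C#C)CCC=C(C)C | intermediate
21 | lithium (3S)-3,7-dimethyloct-6-en-1-yn-1-ide | C[C@H](C#C[Li])CCC=C(C)C | intermediate
22 | trimethyl[(3S)-3,7-dimethyloct-6-en-1-yn-1-yl]silane | C[C@H](C#C[Si](C)(C)C)CCC=C(C)C | intermediate
23 | (2E,6S)-2,6-dimethyl-8-(trimethylsilyl)oct-2-en-7-yn-1-ol | C[C@H](C#C[Si](C)(C)C)CC/C=C(\C)CO | intermediate
24 | [(3S,6E)-8-bromo-3,7-dimethyloct-6-en-1-yn-1-yl]trimethylsilane | C[C@H](C#C[Si](C)(C)C)CC/C=C(\C)CBr | intermediate
25 | (4S)-4-benzyl-1,3-oxazolidin-2-one | O=C1N[C@@H](Cc2ccccc2)CO1 | starting material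
26 | (4S)-4-benzyl-3-(3-methylbut-2-enoyl)-1,3-oxazolidin-2-one | CC(C)=CC(=O)N1[C@@H](Cc2ccccc2)COC1=O | intermediate
27 | sodium (1Z)-1-[(4S)-4-benzyl-2-oxo-1,3-oxazolidin-3-yl]-3-methylbuta-1,3-dien-1-olate | C=C(C)/C=C(\[O-])N1[C@@H](Cc2ccccc2)COC1=O.[Na+] | intermediate
28 | (4S)-4-benzyl-3-[(2S)-2,3-dimethylbut-3-enoyl]-1,3-oxazolidin-2-one | C=C(C)[C@H](C)C(=O)N1[C@@H](Cc2ccccc2)COC1=O | intermediate
29 | (2S)-2,3-dimethylbut-3-en-1-ol | C=C(C)[C@H](C)CO | intermediate
30 | (3S)-4-bromo-2,3-dimethylbut-1-ene | C=C(C)[C@H](C)CBr | intermediate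
31 | [(2S)-2,3-dimethylbut-3-en-1-yl]magnesium bromide | C=C(C)[C@H](C)C[Mg]Br | intermediate
32 | trimethyl[(3S,6E,10R)-3,7,10,11-tetramethyldodeca-6,11-dien-1-yn-1-yl]silane | C[C@H](C#C[Si](C)(C)C)CC/C=C(\C)CC[C@@H](C)C(=C)C | intermediate
33 | (3S,6E,10R)-3,7,10,11-tetramethyldodeca-6,11-dien-1-yne | C[C@H](C#C)CC/C=C(\C)CC[C@@H](C)C(=C)C | intermediate
34 | bis(2-methylpropyl)[(1E,3S,6E,10R)-3,7,10,11-tetramethyldodeca-1,6,11-trien-1-yl]alumane | CC(C)C[Al](CC(C)C)/C=C/[C@@H](C)CC/C=C(\C)CC[C@@H](C)C(=C)C | intermediate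
35 | (1S,3S)-1-[(3S,4E,6S,9E,13R)-3-ethenyl-3,6,10,13,14-pentamethylpentadeca-4,9,14-trien-1-yl]-2,2,3-trimethyl-6-methylidenecyclohexane (CNP0186101.1) | C=C[C@@](C)(/C=C/[C@@H](C)CC/C=C(\C)CC[C@@H](C)C(=C)C)CC[C@H]1C(=C)CC[C@H](C)C1(C)C | target

Total step count: 22. Longest linear sequence: 11 steps (steps 1–7, 9–11 and 22).

Steps most likely to fail

1. Step 7 (cycloisomerisation). The insertion may run through a boat-like or metallacyclic pathway that places the new C1 substituent equatorial (cis isomer); β-hydride loss may occur from C1–H and give the conjugated 1,3-diene; closure next to the quaternary carbon may be slow. The fallback sets out from 7 and returns at 15. Alcohol 7 is converted through its triflate 8 and C-alkylation of the dilithio dianion of 2-methylprop-2-en-1-ol (n-BuLi, TMEDA) into (5S,7E)-5,6,6-trimethyl-2-methylidenenon-7-en-1-ol F1. Ring-closing metathesis (second-generation Ru carbene catalyst, toluene, 80 °C, loss of propene) closes the ring as [(4S)-3,3,4-trimethylcyclohex-1-en-1-yl]methanol F2. A Johnson–Claisen rearrangement (MeC(OEt)3, cat. EtCO2H, 140 °C) then forms the C1–CH2 bond axially, anti to the pseudo-axial C2 methyl with the C3 methyl equatorial, which should give ethyl 2-[(1S,3S)-2,2,3-trimethyl-6-methylidenecyclohexyl]acetate F3 with the exocyclic methylene in place. LiAlH4 gives 2-[(1S,3S)-2,2,3-trimethyl-6-methylidenecyclohexyl]ethan-1-ol F4, and I2/PPh3/imidazole gives (1S,3S)-1-(2-iodoethyl)-2,2,3-trimethyl-6-methylidenecyclohexane F5. Zinc insertion and Pd-catalysed Negishi coupling with 13 give 15.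

2. Step 22 (allylic substitution). The catalyst may discriminate poorly between the methyl and CH2CH2 branches on C3 of 17, eroding selectivity at the quaternary centre; SN2 attack at C1 or transfer of an isobutyl or alkynyl group from aluminium may compete. The fallback sets out from 16 (together with 33) and returns at 35. Sharpless asymmetric epoxidation of 16 (Ti(OiPr)4, D-(−)-diethyl tartrate, t-BuOOH, −20 °C) gives [(2R,3R)-3-methyl-3-{2-[(1S,3S)-2,2,3-trimethyl-6-methylidenecyclohexyl]ethyl}oxiran-2-yl]methanol F7. The diethylalkynylalane made from 33 (n-BuLi, Et2AlCl) opens the epoxide at the tertiary C3 with inversion and gives (2S,3R)-3-methyl-3-[(3S,6E,10R)-3,7,10,11-tetramethyldodeca-6,11-dien-1-yn-1-yl]-5-[(1S,3S)-2,2,3-trimethyl-6-methylidenecyclohexyl]pentane-1,2-diol F8. Dissolving-metal reduction (Na, NH3/THF, −78 °C) gives (2S,3R)-3-methyl-3-[(1E,3S,6E,10R)-3,7,10,11-tetramethyldodeca-1,6,11-trien-1-yl]-5-[(1S,3S)-2,2,3-trimethyl-6-methylidenecyclohexyl]pentane-1,2-diol F9. Corey–Winter olefination through the cyclic thiocarbonate (1,3-dioxolane-2-thione) of this diol F10 (thiocarbonyldiimidazole, then P(OMe)3, heat) turns the diol into the vinyl group and gives 35.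

3. Step 9 (hydroboration and coupling). The 1,1-disubstituted exocyclic alkene may be hydroborated in competition with the vinyl group; transfer of the primary alkyl group from the hindered trialkylborane may be sluggish; base may eliminate triflate from 13. The fallback sets out from 11 and returns at 15. Hydrozirconation of 11 with Cp2Zr(H)Cl (THF, 23 °C) adds to the monosubstituted alkene far faster than to the 1,1-disubstituted one, and iodinolysis gives (1S,3S)-1-(2-iodoethyl)-2,2,3-trimethyl-6-methylidenecyclohexane F6 (the same iodide as in the first fallback). Zinc insertion (Zn, LiCl, THF) and Pd-catalysed Negishi coupling with 13 give 15.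

Further compounds
F1 | step 7 | (5S,7E)-5,6,6-trimethyl-2-methylidenenon-7-en-1-ol | C/C=C/C(C)(C)[C@@H](C)CCC(=C)CO
F2 | step 7 | [(4S)-3,3,4-trimethylcyclohex-1-en-1-yl]methanol | OCC1=CC(C)(C)[C@@H](C)CC1
F3 | step 7 | ethyl 2-[(1S,3S)-2,2,3-trimethyl-6-methylidenecyclohexyl]acetate | CCOC(=O)C[C@H]1C(=C)CC[C@H](C)C1(C)C
F4 | step 7 | 2-[(1S,3S)-2,2,3-trimethyl-6-methylidenecyclohexyl]ethan-1-ol | OCC[C@H]1C(=C)CC[C@H](C)C1(C)C
F5 | step 7 | (1S,3S)-1-(2-iodoethyl)-2,2,3-trimethyl-6-methylidenecyclohexane | ICC[C@H]1C(=C)CC[C@H](C)C1(C)C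
F6 | step 9 | (1S,3S)-1-(2-iodoethyl)-2,2,3-trimethyl-6-methylidenecyclohexane | ICC[C@H]1C(=C)CC[C@H](C)C1(C)C
F7 | step 22 | [(2R,3R)-3-methyl-3-{2-[(1S,3S)-2,2,3-trimethyl-6-methylidenecyclohexyl]ethyl}oxiran-2-yl]methanol | OC[C@H]1O[C@]1(C)CC[C@H]2C(=C)CC[C@H](C)C2(C)C
F8 | step 22 | (2S,3R)-3-methyl-3-[(3S,6E,10R)-3,7,10,11-tetramethyldodeca-6,11-dien-1-yn-1-yl]-5-[(1S,3S)-2,2,3-trimethyl-6-methylidenecyclohexyl]pentane-1,2-diol | OC[C@@H](O)[C@@](C)(C#C[C@@H](C)CC/C=C(\C)CC[C@@H](C)C(=C)C)CC[C@H]1C(=C)CC[C@H](C)C1(C)C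
F9 | step 22 | (2S,3R)-3-methyl-3-[(1E,3S,6E,10R)-3,7,10,11-tetramethyldodeca-1,6,11-trien-1-yl]-5-[(1S,3S)-2,2,3-trimethyl-6-methylidenecyclohexyl]pentane-1,2-diol | OC[C@@H](O)[C@@](C)(/C=C/[C@@H](C)CC/C=C(\C)CC[C@@H](C)C(=C)C)CC[C@H]1C(=C)CC[C@H](C)C1(C)C
F10 | step 22 | cyclic thiocarbonate (1,3-dioxolane-2-thione) of the 1,2-diol F9, configuration unchanged | S=C1OC[C@@H](O1)[C@@](C)(/C=C/[C@@H](C)CC/C=C(\C)CC[C@@H](C)C(=C)C)CC[C@H]2C(=C)CC[C@H](C)C2(C)C
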